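The target is cut at two bonds of the 6-methylflavan (unit B): O1–C8a and C8–CH2. In unit B the pyran oxygen (on C8a) and the bridge carbon (on C8) sit on neighbouring carbons of a fully substituted benzene ring, which is the pattern an aryne leaves behind after a nucleophile and an electrophile add across it. In one operation LiTMP generates the C8–C8a aryne from an open-chain (S)-3-aryl-1-phenylpropan-1-ol carrying bromine at the future C8a and a MOM ether at C7, the alkoxide closes the pyran ring, and the C8 aryllithium adds to the 8-carbaldehyde of the second flavan (unit A). Both C2 centres come from catalyst-controlled ketone reductions.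

Key step: step 17

Remark on the chemistry: flavan (2-phenylchromane) numbering O1, C2–C4, C4a, C5–C8, C8a is used for both halves; unit A has no C6 methyl, unit B has one; MOM = methoxymethyl. The target, the key-step precursor 22 and the key-step product 25 were checked atom by atom and are mutually consistent, with both C2 centres (S). 5-Bromobenzene-1,3-diol is assumed to be commercially available.

Design note: both formyl groups are introduced on symmetrical resorcinols, so the site of formylation is not in question, and the two phenols are then told apart by the hydrogen bond to the aldehyde. Unit A is closed by palladium-catalysed etherification and formylated through its 8-bromide, because its ring keeps a second acidic hydrogen (C6–H between OMe and OMOM) that could compete in an aryne sequence.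

**Unit A aldehyde (steps 1–9)**

Step 1
Reactants: 1 5-bromobenzene-1,3-diol
Product: 3 2-bromo-4,6-dihydroxybenzaldehyde, via aryl iminium chloride 2 (not isolated)
Conditions: POCl3, DMF, MeCN, 0 °C to rt; then H2O, 50 °C
Reagents that add atoms: N,N-dimethylformamide, CN(C)C=O (formyl carbon); water, O (formyl oxygen)
Why: Vilsmeier–Haack formylation, in which the chloroiminium ion should attack C4 (equivalent to C6 by symmetry), ortho and para to the two hydroxyls as with resorcinol and orcinol, and hydrolysis of the iminium salt gives the aldehyde.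

Step 2
Reactants: 3 2-bromo-4,6-dihydroxybenzaldehyde
Product: 4 2-bromo-6-hydroxy-4-(methoxymethoxy)benzaldehyde
Conditions: MOMCl (1.05 equiv), K2CO3, acetone, 0 °C to rt
Reagents that add atoms: chloromethyl methyl ether, COCCl
Why: Williamson-type O-alkylation that should take only the para 4-OH, because the 6-OH is held in a hydrogen bond to the formyl oxygen and is less acidic and less nucleophilic.

Step 3
Reactants: 4 2-bromo-6-hydroxy-4-(methoxymethoxy)benzaldehyde
Product: 5 2-bromo-6-methoxy-4-(methoxymethoxy)benzaldehyde
Conditions: MeI, K2CO3, DMF, 40 °C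
Reagents that add atoms: iodomethane, CI
Why: Williamson O-methylation of the remaining chelated phenol under slightly more forcing conditions, to which the MOM ether, the aldehyde and the aryl bromide are inert.

Step 4
Reactants: 5 2-bromo-6-methoxy-4-(methoxymethoxy)benzaldehyde; 6 acetophenone
Product: 7 (E)-3-[2-bromo-6-methoxy-4-(methoxymethoxy)phenyl]-1-phenylprop-2-en-1-one
Conditions: KOH, EtOH/H2O, rt
Reagents that add atoms: none
Why: Claisen–Schmidt condensation of a non-enolisable aldehyde with the acetophenone enolate, the E1cB dehydration giving the conjugated (E)-enone.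

Step 5
Reactants: 7 (E)-3-[2-bromo-6-methoxy-4-(methoxymethoxy)phenyl]-1-phenylprop-2-en-1-one
Product: 8 3-[2-bromo-6-methoxy-4-(methoxymethoxy)phenyl]-1-phenylpropan-1-one
Conditions: H2 (4 atm), RhCl(PPh3)3 (5 mol%), toluene/EtOH, 50 °C
Reagents that add atoms: none
Why: homogeneous rhodium-catalysed hydrogenation saturates the disubstituted enone C=C and should leave the aryl bromide, the aryl ketone and the MOM ether untouched, which heterogeneous palladium would not guarantee.

Step 6
Reactants: 8 3-[2-bromo-6-methoxy-4-(methoxymethoxy)phenyl]-1-phenylpropan-1-one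
Product: 9 (S)-3-[2-bromo-6-methoxy-4-(methoxymethoxy)phenyl]-1-phenylpropan-1-ol
Conditions: (R)-2-methyl-CBS-oxazaborolidine (20 mol%), BH3·SMe2, THF, −20 °C; then MeOH, H2O
Reagents that add atoms: none
Why: Corey–Bakshi–Shibata reduction in which phenyl is the large and CH2CH2Ar the small ketone substituent, so the (R)-oxazaborolidine should deliver hydride to the face that gives the (S)-carbinol, as it does for propiophenone.

Step 7
Reactants: 9 (S)-3-[2-bromo-6-methoxy-4-(methoxymethoxy)phenyl]-1-phenylpropan-1-ol
Product: 10 (2S)-5-methoxy-7-(methoxymethoxy)-2-phenylchromane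
Conditions: Pd(OAc)2 (3 mol%), rac-2-(di-tert-butylphosphino)-1,1'-binaphthyl (4 mol%), Cs2CO3, toluene, 80 °C
Reagents that add atoms: none
Why: intramolecular Buchwald–Hartwig etherification (oxidative addition of zerovalent palladium to C–Br, alkoxide coordination, C–O reductive elimination from the bulky phosphine complex), in which the carbinol C–O bond is not touched, so (S) is carried into C2.

Step 8
Reactants: 10 (2S)-5-methoxy-7-(methoxymethoxy)-2-phenylchromane
Product: 11 (2S)-8-bromo-5-methoxy-7-(methoxymethoxy)-2-phenylchromane
Conditions: NBS (1.0 equiv), NaHCO3, CH2Cl2, −40 to 0 °C, dark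
Reagents that add atoms: N-bromosuccinimide, O=C1CCC(=O)N1Br
Why: electrophilic aromatic bromination that should go to C8 (para to the C5 methoxy, flanked by the tied-back ring oxygen O1) in preference to the more crowded C6 between two freely rotating alkoxy groups, the usual outcome for 5,7-dialkoxyflavans.

Step 9
Reactants: 11 (2S)-8-bromo-5-methoxy-7-(methoxymethoxy)-2-phenylchromane
Product: 13 (2S)-5-methoxy-7-(methoxymethoxy)-2-phenylchromane-8-carbaldehyde, via 8-lithiochromane 12 (not isolated)
Conditions: n-BuLi, THF, −78 °C; DMF, −78 to 0 °C; then H2O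
Reagents that add atoms: N,N-dimethylformamide, CN(C)C=O
Why: bromine–lithium exchange followed by Bouveault formylation with DMF, the formyl position being fixed by the bromine and the aryllithium being stabilised by the flanking MOM ether and O1.

**Unit B bromo alcohol (steps 10–16)**

Step 10
Reactants: 14 5-bromo-1,3-dimethoxy-2-methylbenzene
Product: 15 5-bromo-2-methylbenzene-1,3-diol
Conditions: BBr3 (3 equiv), CH2Cl2, −78 °C to rt; then H2O
Reagents that add atoms: none
Why: Lewis-acid ether cleavage (bromide attacks the methyl group of the boron-complexed ether) removes both methyl groups and leaves the aryl bromide alone, giving a symmetrical resorcinol.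

Step 11
Reactants: 15 5-bromo-2-methylbenzene-1,3-diol
Product: 17 6-bromo-2,4-dihydroxy-3-methylbenzaldehyde, via aryl iminium chloride 16 (not isolated)
Conditions: POCl3, DMF, MeCN, 0 °C to rt; then H2O, 50 °C
Reagents that add atoms: N,N-dimethylformamide, CN(C)C=O (formyl carbon); water, O (formyl oxygen)
Why: Vilsmeier–Haack formylation for which C4 and C6 are the only ring hydrogens and are equivalent, so a single aldehyde can form.

Step 12
Reactants: 17 6-bromo-2,4-dihydroxy-3-methylbenzaldehyde
Product: 18 6-bromo-2-hydroxy-4-(methoxymethoxy)-3-methylbenzaldehyde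
Conditions: MOMCl (1.05 equiv), K2CO3, acetone, 0 °C to rt
Reagents that add atoms: chloromethyl methyl ether, COCCl
Why: Williamson-type O-alkylation selective for the 4-OH, since the 2-OH is hydrogen-bonded to the aldehyde and shielded by the methyl group.

Step 13
Reactants: 18 6-bromo-2-hydroxy-4-(methoxymethoxy)-3-methylbenzaldehyde
Product: 19 6-bromo-2-methoxy-4-(methoxymethoxy)-3-methylbenzaldehyde
Conditions: MeI, K2CO3, DMF, 50 °C
Reagents that add atoms: iodomethane, CI
Why: Williamson O-methylation of the chelated, hindered phenol with a small electrophile in a dipolar aprotic solvent.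

Step 14
Reactants: 19 6-bromo-2-methoxy-4-(methoxymethoxy)-3-methylbenzaldehyde; 6 acetophenone
Product: 20 (E)-3-[6-bromo-2-methoxy-4-(methoxymethoxy)-3-methylphenyl]-1-phenylprop-2-en-1-one
Conditions: KOH, EtOH/H2O, rt to 40 °C
Reagents that add atoms: none
Why: Claisen–Schmidt condensation as in step 4, giving the (E)-enone by E1cB dehydration.

Step 15
Reactants: 20 (E)-3-[6-bromo-2-methoxy-4-(methoxymethoxy)-3-methylphenyl]-1-phenylprop-2-en-1-one
Product: 21 3-[6-bromo-2-methoxy-4-(methoxymethoxy)-3-methylphenyl]-1-phenylpropan-1-one
Conditions: H2 (4 atm), RhCl(PPh3)3 (5 mol%), toluene/EtOH, 50 °C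
Reagents that add atoms: none
Why: homogeneous rhodium-catalysed hydrogenation of the enone C=C as in step 5, without hydrogenolysis of the C–Br bond.

Step 16
Reactants: 21 3-[6-bromo-2-methoxy-4-(methoxymethoxy)-3-methylphenyl]-1-phenylpropan-1-one
Product: 22 (S)-3-[6-bromo-2-methoxy-4-(methoxymethoxy)-3-methylphenyl]-1-phenylpropan-1-ol
Conditions: (R)-2-methyl-CBS-oxazaborolidine (20 mol%), BH3·SMe2, THF, −20 °C; then MeOH, H2O
Reagents that add atoms: none
Why: Corey–Bakshi–Shibata reduction with the same facial preference as in step 6, setting the (S)-carbinol that becomes C2 of unit B.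

**Union and end game (steps 17–19)**

Step 17
Reactants: 22 (S)-3-[6-bromo-2-methoxy-4-(methoxymethoxy)-3-methylphenyl]-1-phenylpropan-1-ol; 13 (2S)-5-methoxy-7-(methoxymethoxy)-2-phenylchromane-8-carbaldehyde
Product: 25 [(2S)-5-methoxy-7-(methoxymethoxy)-2-phenylchroman-8-yl][(2S)-5-methoxy-7-(methoxymethoxy)-6-methyl-2-phenylchroman-8-yl]methanol (bis-MOM diarylcarbinol; both carbinol epimers), via aryne lithium alkoxide 23 (not isolated), via 8-lithiochromane 24 (not isolated)
Conditions: LiTMP (2.2 equiv per 22; from 2,2,6,6-tetramethylpiperidine and n-BuLi), THF, −78 to −10 °C; then 13 (0.8 equiv), −78 to −20 °C; then H2O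
Reagents that add atoms: none
Why: Two equivalents of LiTMP are consumed: one deprotonates the hydroxyl, the second lithiates C8, whose hydrogen is the only one on the ring and is acidified by the flanking bromine and MOM ether, and on warming the 2-bromoaryllithium expels LiBr to give the C8–C8a aryne 23. The tethered alkoxide should add to C8a in a 6-exo-dig closure (O1–C8a bond, pyran ring of unit B), leaving the carbanion at C8 as aryllithium 24, held by the C7 MOM ether and O1, which then adds to the aldehyde of 13 and forms the C8–bridge bond. The closest known reaction type is the anionic aryne cyclisation of a haloarene bearing a tethered heteroatom nucleophile with electrophilic trapping of the ortho-metallated product, joined to the ordinary addition of a 2,6-dioxygenated aryllithium to a benzaldehyde. No stereocentre of the target is created: the oxygen-bearing carbon of the side chain is a spectator, so C2 of unit B keeps the (S) configuration from step 16, and the new carbinol centre is removed in step 18. The step needs site selectivity in the lithiation, secured by the C6 methyl (no other ring hydrogen), and regioselectivity in the addition to the aryne, secured by the three-atom tether (six- rather than seven-membered ring) and by the inductive effect of the C7 oxygen, which places the negative charge at C8. Chemoselectivity towards the aldehyde is secured by adding 13 only after the aryne has been consumed and by using 22 in slight excess so that little free amide remains.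

Step 18
Reactants: 25 bis-MOM diarylcarbinol
Product: 26 (2S)-5-methoxy-8-{[(2S)-5-methoxy-7-(methoxymethoxy)-6-methyl-2-phenylchroman-8-yl]methyl}-7-(methoxymethoxy)-2-phenylchromane (bis-MOM diarylmethane)
Conditions: Et3SiH (5 equiv), CF3CO2H (3 equiv), CH2Cl2, −20 to 0 °C; then aq NaHCO3
Reagents that add atoms: none
Why: ionic hydrogenation, in which the carbinol ionises readily to a diarylmethyl cation stabilised by three ortho/para oxygens on each ring and takes hydride from the silane, while the short exposure to little acid at low temperature should spare most of the MOM ethers (any phenol set free early converges in step 19).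

Step 19
Reactants: 26 bis-MOM diarylmethane
Product: 27 (2S)-8-{[(2S)-7-hydroxy-5-methoxy-2-phenylchroman-8-yl]methyl}-5-methoxy-6-methyl-2-phenylchroman-7-ol (CNP0114750.1)
Conditions: HCl (2 M), MeOH/THF, 45 °C
Reagents that add atoms: none
Why: acid-catalysed acetal exchange removes both MOM groups, methanol capturing the methoxymethyl cation as dimethoxymethane so that it cannot alkylate the free C6 position of unit A, while the aryl methyl ethers, the pyran rings and both C2 centres are untouched.

**Compound list**

1 | 5-bromobenzene-1,3-diol | Oc1cc(O)cc(Br)c1 | starting material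
2 | N-[(2-bromo-4,6-dihydroxyphenyl)methylidene]-N-methylmethanaminium chloride | C[N+](C)=Cc1c(O)cc(O)cc1Br.[Cl-] | intermediate (not isolated)
3 | 2-bromo-4,6-dihydroxybenzaldehyde | O=Cc1c(O)cc(O)cc1Br | intermediate
4 | 2-bromo-6-hydroxy-4-(methoxymethoxy)benzaldehyde | COCOc1cc(O)c(C=O)c(Br)c1 | intermediate
5 | 2-bromo-6-methoxy-4-(methoxymethoxy)benzaldehyde | COCOc1cc(OC)c(C=O)c(Br)c1 | intermediate
6 | acetophenone | CC(=O)c1ccccc1 | starting material
7 | (E)-3-[2-bromo-6-methoxy-4-(methoxymethoxy)phenyl]-1-phenylprop-2-en-1-one | COCOc1cc(OC)c(/C=C/C(=O)c2ccccc2)c(Br)c1 | intermediate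
8 | 3-[2-bromo-6-methoxy-4-(methoxymethoxy)phenyl]-1-phenylpropan-1-one | COCOc1cc(OC)c(CCC(=O)c2ccccc2)c(Br)c1 | intermediate
9 | (S)-3-[2-bromo-6-methoxy-4-(methoxymethoxy)phenyl]-1-phenylpropan-1-ol | COCOc1cc(OC)c(CC[C@H](O)c2ccccc2)c(Br)c1 | intermediate
10 | (2S)-5-methoxy-7-(methoxymethoxy)-2-phenylchromane | COc1cc(OCOC)cc2c1CC[C@@H](c1ccccc1)O2 | intermediate
11 | (2S)-8-bromo-5-methoxy-7-(methoxymethoxy)-2-phenylchromane | COc1cc(OCOC)c(Br)c2c1CC[C@@H](c1ccccc1)O2 | intermediate
12 | [(2S)-5-methoxy-7-(methoxymethoxy)-2-phenylchroman-8-yl]lithium | COc1cc(OCOC)c([Li])c2c1CC[C@@H](c1ccccc1)O2 | intermediate (not isolated)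
13 | (2S)-5-methoxy-7-(methoxymethoxy)-2-phenylchromane-8-carbaldehyde | COc1cc(OCOC)c(C=O)c2c1CC[C@@H](c1ccccc1)O2 | intermediate
14 | 5-bromo-1,3-dimethoxy-2-methylbenzene | COc1cc(Br)cc(OC)c1C | starting material
15 | 5-bromo-2-methylbenzene-1,3-diol | Cc1c(O)cc(Br)cc1O | intermediate
16 | N-[(6-bromo-2,4-dihydroxy-3-methylphenyl)methylidene]-N-methylmethanaminium chloride | C[N+](C)=Cc1c(Br)cc(O)c(C)c1O.[Cl-] | intermediate (not isolated)
17 | 6-bromo-2,4-dihydroxy-3-methylbenzaldehyde | Cc1c(O)cc(Br)c(C=O)c1O | intermediate
18 | 6-bromo-2-hydroxy-4-(methoxymethoxy)-3-methylbenzaldehyde | COCOc1cc(Br)c(C=O)c(O)c1C | intermediate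
19 | 6-bromo-2-methoxy-4-(methoxymethoxy)-3-methylbenzaldehyde | COCOc1cc(Br)c(C=O)c(OC)c1C | intermediate
20 | (E)-3-[6-bromo-2-methoxy-4-(methoxymethoxy)-3-methylphenyl]-1-phenylprop-2-en-1-one | COCOc1cc(Br)c(/C=C/C(=O)c2ccccc2)c(OC)c1C | intermediate
21 | 3-[6-bromo-2-methoxy-4-(methoxymethoxy)-3-methylphenyl]-1-phenylpropan-1-one | COCOc1cc(Br)c(CCC(=O)c2ccccc2)c(OC)c1C | intermediate
22 | (S)-3-[6-bromo-2-methoxy-4-(methoxymethoxy)-3-methylphenyl]-1-phenylpropan-1-ol | COCOc1cc(Br)c(CC[C@H](O)c2ccccc2)c(OC)c1C | intermediate
23 | lithium (S)-3-[2-methoxy-4-(methoxymethoxy)-3-methyl-5,6-didehydrophenyl]-1-phenylpropan-1-olate (C8–C8a aryne) | COCOC1=C(C)C(OC)=C(CC[C@H]([O-])c2ccccc2)C#C1.[Li+] | intermediate (not isolated)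
24 | [(2S)-5-methoxy-7-(methoxymethoxy)-6-methyl-2-phenylchroman-8-yl]lithium | COCOc1c(C)c(OC)c2c(c1[Li])O[C@H](c1ccccc1)CC2 | intermediate (not isolated)
25 | [(2S)-5-methoxy-7-(methoxymethoxy)-2-phenylchroman-8-yl][(2S)-5-methoxy-7-(methoxymethoxy)-6-methyl-2-phenylchroman-8-yl]methanol (both carbinol epimers) | COc1cc(OCOC)c(C(O)c2c(OCOC)c(C)c(OC)c3c2O[C@H](c2ccccc2)CC3)c2c1CC[C@@H](c1ccccc1)O2 | intermediate
26 | (2S)-5-methoxy-8-{[(2S)-5-methoxy-7-(methoxymethoxy)-6-methyl-2-phenylchroman-8-yl]methyl}-7-(methoxymethoxy)-2-phenylchromane | COc1cc(OCOC)c(Cc2c(OCOC)c(C)c(OC)c3c2O[C@H](c2ccccc2)CC3)c2c1CC[C@@H](c1ccccc1)O2 | intermediate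
27 | (2S)-8-{[(2S)-7-hydroxy-5-methoxy-2-phenylchroman-8-yl]methyl}-5-methoxy-6-methyl-2-phenylchroman-7-ol | COc1cc(O)c(Cc2c(O)c(C)c(OC)c3c2O[C@H](c2ccccc2)CC3)c2c1CC[C@@H](c1ccccc1)O2 | target

Total step count: 19. Longest linear sequence: 12 steps (steps 1 to 9, then 17, 18 and 19).

**Steps most likely to fail**

1. Step 17. The C8 aryllithium may be protonated before it meets the hindered aldehyde, the amide or amine may add to the aryne in competition with the tethered alkoxide, or addition to the di-ortho-substituted aldehyde may stall. Fallback: setting out from 22, the pyran ring would be closed by the etherification of step 7 (Pd(OAc)2, rac-2-(di-tert-butylphosphino)-1,1'-binaphthyl, Cs2CO3, toluene, 80 °C) to give (2S)-5-methoxy-7-(methoxymethoxy)-6-methyl-2-phenylchromane F1. NBS in CH2Cl2 would then brominate C8, the only ring hydrogen left, to give (2S)-8-bromo-5-methoxy-7-(methoxymethoxy)-6-methyl-2-phenylchromane F2. Bromine–lithium exchange with n-BuLi in THF at −78 °C would give the same aryllithium 24, which is added to 13 to rejoin the route at 25.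

2. Step 8. Site selectivity between C6 and C8 may be poor, or a second bromination may follow. Fallback: setting out from 9, LiTMP (2.2 equiv) in THF (−78 to −10 °C) would generate lithium (S)-3-[6-methoxy-4-(methoxymethoxy)-2,3-didehydrophenyl]-1-phenylpropan-1-olate F3, whose alkoxide closes the ring to aryllithium 12. DMF then gives 13, where the route is rejoined, bypassing 10 and 11. The formyl position then follows from where the bromine sat in 9, not from the relative nucleophilicity of C6 and C8. Competing lithiation at the hydrogen between the methoxy and MOM groups is the reason this is not the main route.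

3. Step 18. The diarylmethyl cation, stabilised by six oxygen donors, may take hydride slowly and instead fragment by ipso-protonation. MOM groups may also be lost early and their cation captured by C6 of unit A. Fallback: setting out from 25, NaH, CS2 and MeI in THF would give O-{[(2S)-5-methoxy-7-(methoxymethoxy)-2-phenylchroman-8-yl][(2S)-5-methoxy-7-(methoxymethoxy)-6-methyl-2-phenylchroman-8-yl]methyl} S-methyl carbonodithioate F4. Bu3SnH with AIBN in toluene at 90 °C would then cleave the benzylic C–O bond by a radical chain (Barton–McCombie deoxygenation) without any acid, rejoining the route at 26.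

**Further compounds**

F1 | step 17 | (2S)-5-methoxy-7-(methoxymethoxy)-6-methyl-2-phenylchromane | COc1c(C)c(OCOC)cc2c1CC[C@@H](c1ccccc1)O2
F2 | step 17 | (2S)-8-bromo-5-methoxy-7-(methoxymethoxy)-6-methyl-2-phenylchromane | COc1c(C)c(OCOC)c(Br)c2c1CC[C@@H](c1ccccc1)O2
F3 | step 8 | lithium (S)-3-[6-methoxy-4-(methoxymethoxy)-2,3-didehydrophenyl]-1-phenylpropan-1-olate | COCOC1=CC(OC)=C(CC[C@H]([O-])c2ccccc2)C#C1.[Li+]
F4 | step 18 | O-{[(2S)-5-methoxy-7-(methoxymethoxy)-2-phenylchroman-8-yl][(2S)-5-methoxy-7-(methoxymethoxy)-6-methyl-2-phenylchroman-8-yl]methyl} S-methyl carbonodithioate | COc1cc(OCOC)c(C(OC(=S)SC)c2c(OCOC)c(C)c(OC)c3c2O[C@H](c2ccccc2)CC3)c2c1CC[C@@H](c1ccccc1)O2
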